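A neighbouring flask, charged alike but with twice the second substrate, is the test at the end of this reckoning for the flask below.

starting material 0.17 M; second substrate 0.170 M; reagent 0.204 M; free catalyst 0.85 mM; added ligand 0.75 mM

    starting material + free catalyst ⇌ catalyst intermediate A (K1 = 1.87 M⁻¹, k1 = 64.6 M⁻¹ s⁻¹)
    reagent + catalyst intermediate A → free catalyst + target (k2 = 857 M⁻¹ s⁻¹)
    second substrate + free catalyst ⇌ catalyst intermediate B (K3 = 18 M⁻¹, k3 = 40.0 M⁻¹ s⁻¹)
    reagent + catalyst intermediate B → free catalyst + second product (k4 = 14.4 M⁻¹ s⁻¹)
    catalyst intermediate B → spent catalyst (k5 = 0.0211 s⁻¹)
    free catalyst + added ligand ⇌ idle complex (K6 = 308 M⁻¹, k6 = 3040 M⁻¹ s⁻¹)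

1. apparent order in reagent when 30% of the starting material are converted (percent change of the rate of making target for one percent more reagent charged)
2. apparent order in second substrate when 30% of the starting material are converted (percent change of the rate of making target for one percent more second substrate charged)

My own reckoning freezes the charges and lets the forms of the catalyst balance one another, catalyst being far scarcer than either substrate. The balance reads as a small ledger for catalyst intermediate B. Free catalyst enters it at 6.80 s⁻¹. Intermediate B leaves by reversal at 2.22 s⁻¹, by reagent at 2.94 s⁻¹, and by spending at 0.0211 s⁻¹, which is slower than either.

Entry over the summed exits gives the hold ratio, intermediate B per free catalyst in steady balance: 1.31. It lies below the equilibrium value 3.1. Intermediate A adds 0.0525 per free catalyst and idle complex 0.231, so intermediate B holds 50.6% of the live catalyst.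

Reagent traps 83.5% of intermediate A. A given conversion therefore needs a fixed sum of free catalyst over time, and spending scales with the hold ratio times that sum. At the asked conversion this reckoning puts the loss at 21.5% of the catalyst charged.

At equal conversion, then, the order in second substrate is −0.780. Reagent shortens the hold ratio by its share of the exits, adds the untrapped share of intermediate A, and is amplified by charge over reagent left after target, giving 0.810.

The forecast gave 1 in reagent (0.85 to 1.2) and −0.95 in second substrate (−1.15 to −0.75), reasoning that “Second substrate strongly sequesters catalyst in intermediate B”. Its order in reagent is higher than mine, and its order in second substrate is lower than mine.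

The simulation gives 1.0 in reagent, higher than my reckoning, and −0.94 in second substrate, lower than my reckoning, both inside the forecast's ranges. In this flask at 4.00 s, intermediate B stood at 49.3% and free catalyst at 36.9%, a reading of 1.34 against the hold ratio 1.31, while step 5 had made 4.14% spent catalyst, rising to 19.6% by 20.0 s. Doubling the hold ratio in the neighbouring flask doubles the reckoned loss and gives a reckoned rate factor of 0.482, and the simulated factor is 0.386.

Its constants come from no measurement; the result is computed.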